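**Retrosynthetic overview**
- Target ⇐ site-selective acetylation of the tricyclic diol ⇐ transannular opening of a cyclohexene oxide by the oxane 3-OH (oxepane bridge, last ring).
- Bromo-oxane ⇐ ring expansion (1,2-oxygen shift through a bicyclic epoxonium ion, bromide return) of a 5-(2-hydroxyprop-2-yl)oxolane ⇐ 5-exo opening of an (S)-prenyl epoxide by the tertiary alcohol.
- Open-chain triol diene ⇐ double reduction of a silyloxy diketone ⇐ Cu–box Mukaiyama aldol of a silyl dienol ether with 6-methylhept-5-ene-2,3-dione (two stereocentres).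
- Pieces: m-cresol (silylation, Birch reduction); 4-methylpent-3-enoic acid plus ethyl vinyl ether (Weinreb ketone synthesis).
- Ring order: carbocycle (from the arene) → oxolane → oxane (ring expansion) → oxepane bridge.

Assumption: catalysts and reagents (Cu–box complex, both enantiomers of the Shi ketone, TBSCl, TESOTf) are purchasable and are not counted as starting materials.

Step 1
Reactants: 1 3-methylphenol
Product: 2 tert-butyldimethyl(3-methylphenoxy)silane
Conditions: TBSCl, imidazole, DMF, rt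
Reagents that add atoms: tert-butyldimethylsilyl chloride, CC(C)(C)[Si](C)(C)Cl
Why: Standard phenol O-silylation (silyl ether protection); the silyl group survives Li/NH3 and later serves as the enol-silane handle.

Step 2
Reactants: 2 tert-butyldimethyl(3-methylphenoxy)silane
Product: 3 tert-butyldimethyl[(5-methylcyclohexa-1,4-dien-1-yl)oxy]silane
Conditions: Li, liq. NH3/THF, t-BuOH, −78 °C
Reagents that add atoms: none
Why: Birch reduction keeps both donor substituents on sp2 carbons, giving the regiodefined silyl enol ether of 3-methylcyclohex-3-enone; no stereocentre is formed.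

Step 3
Reactants: 4 4-methylpent-3-enoic acid
Product: 6 N-methoxy-N,4-dimethylpent-3-enamide, via acyl imidazolide 5 (not isolated)
Conditions: CDI, CH2Cl2, rt; then MeNHOMe·HCl, rt
Reagents that add atoms: N,O-dimethylhydroxylamine hydrochloride, CNOC.Cl
Why: Weinreb amide formation through the acyl imidazolide under near-neutral conditions that leave the β,γ-double bond in place.

Step 4
Reactants: 6 N-methoxy-N,4-dimethylpent-3-enamide; 7 ethyl vinyl ether
Product: 10 6-methylhept-5-ene-2,3-dione, via 1-ethoxyvinyllithium 8 (not isolated), via ethoxy enone 9 (not isolated)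
Conditions: 7, t-BuLi, THF, −78 → 0 °C; then 6, −78 °C; then 1 M HCl, THF, rt
Reagents that add atoms: water, O
Why: Weinreb ketone synthesis with 1-ethoxyvinyllithium as acetyl anion equivalent (the chelated adduct stops at mono-addition), followed by enol ether hydrolysis to the 1,2-diketone.

Step 5
Reactants: 3 tert-butyldimethyl[(5-methylcyclohexa-1,4-dien-1-yl)oxy]silane; 10 6-methylhept-5-ene-2,3-dione
Product: 11 (2S)-2-[(tert-butyldimethylsilyl)oxy]-6-methyl-2-[(1S)-4-methyl-2-oxocyclohex-4-en-1-yl]hept-5-en-3-one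
Conditions: [Cu((S,S)-t-Bu-box)](OTf)2 (10 mol %), CH2Cl2, −78 → −40 °C
Reagents that add atoms: none
Why: Catalytic enantioselective Mukaiyama aldol: the diketone chelates copper through both carbonyls, the less hindered methyl ketone is attacked on its si face (sets the (2S) carbinol), the open transition state gives the syn adduct (sets the ring carbon), and the silyl group transfers to the new tertiary alkoxide.

Step 6
Reactants: 11 (2S)-2-[(tert-butyldimethylsilyl)oxy]-6-methyl-2-[(1S)-4-methyl-2-oxocyclohex-4-en-1-yl]hept-5-en-3-one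
Product: 13 (1S,6R)-6-[(2S,3S)-2,3-dihydroxy-6-methylhept-5-en-2-yl]-3-methylcyclohex-3-en-1-ol, via diol silyl ether 12 (not isolated)
Conditions: L-Selectride (3 equiv), THF, −78 → −20 °C, H2O quench; then 48% aq. HF, MeCN, 0 °C → rt
Reagents that add atoms: none
Why: Bulky-hydride reduction: equatorial attack on the ring ketone gives the cis (axial) alcohol, Felkin–Anh attack on the α-silyloxy ketone (hydride anti to OSi, passing the methyl group) gives the 2,3-syn diol, and HF then cleaves the tertiary silyl ether.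

Step 7
Reactants: 13 (1S,6R)-6-[(2S,3S)-2,3-dihydroxy-6-methylhept-5-en-2-yl]-3-methylcyclohex-3-en-1-ol
Product: 15 (2S,3S,5R)-2-[(1R,6S)-6-hydroxy-4-methylcyclohex-3-en-1-yl]-5-(2-hydroxypropan-2-yl)-2-methyloxolan-3-ol, via epoxy triol 14 (not isolated)
Conditions: ent-Shi ketone (L-fructose-derived, 30 mol %), Oxone (1.2 equiv), K2CO3, Bu4NHSO4, MeCN–DMM/aq. buffer pH 10.5, 0 °C; then CSA (10 mol %), CH2Cl2, 0 °C
Reagents that add atoms: Oxone (potassium peroxymonosulfate), [K+].[O-]S(=O)(=O)OO
Why: Shi asymmetric epoxidation gives the (S)-epoxide of the unhindered prenyl alkene (the ring alkene is mismatched with this catalyst enantiomer and should react more slowly), and acid-catalysed 5-exo epoxide opening by the tertiary alcohol, as in linalool oxide formation, inverts the CH carbon to the (5R) oxolane centre.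

Step 8
Reactants: 15 (2S,3S,5R)-2-[(1R,6S)-6-hydroxy-4-methylcyclohex-3-en-1-yl]-5-(2-hydroxypropan-2-yl)-2-methyloxolan-3-ol
Product: 18 (2S,3S,5S)-5-bromo-2-[(1R,6S)-6-hydroxy-4-methylcyclohex-3-en-1-yl]-2,6,6-trimethyloxan-3-ol, via tris-TMS ether 16 (not isolated), via bis-TMS bromo-oxane 17 (not isolated)
Conditions: TMSBr (4.5 equiv), 2,6-di-tert-butyl-4-methylpyridine (3.3 equiv), ZnBr2 (20 mol %), CH2Cl2, −40 → 0 °C; then 1 M HCl–THF, 0 °C, NaHCO3 wash
Reagents that add atoms: bromotrimethylsilane, C[Si](C)(C)Br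
Why: Proposed new method: silylation makes the tertiary carbinol a siloxy leaving group that TMSBr ionises with anchimeric help of the ring oxygen to a bicyclic epoxonium (1-oxoniabicyclo[3.1.0]hexane) ion; bromide returns reversibly at the tertiary carbon and, under ZnBr2 equilibration, at the secondary carbon anti to the C–O bond, which enlarges the oxolane to the oxane, moves the oxygen to the CMe2 carbon and sets the equatorial (5S)-bromide by inversion (the hindered base removes HBr so the ring alkene is untouched); the closest known reactions are oxolane-to-oxane ring expansions of exocyclic secondary sulfonates with oxygen nucleophiles and the TMSBr deoxybromination of tertiary alcohols.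

Step 9
Reactants: 18 (2S,3S,5S)-5-bromo-2-[(1R,6S)-6-hydroxy-4-methylcyclohex-3-en-1-yl]-2,6,6-trimethyloxan-3-ol
Product: 20 (1R,2S,5S,7S,9R,10R,12S)-5-bromo-2,4,4,9-tetramethyl-3,8-dioxatricyclo[7.2.2.0^2,7]tridecane-10,12-diol, via ring epoxide 19 (not isolated)
Conditions: Shi ketone (D-fructose-derived, 30 mol %), Oxone, K2CO3, Bu4NHSO4, MeCN–DMM/aq. buffer, 0 °C; then CSA (10 mol %), CH2Cl2–HFIP 4:1, −20 → 0 °C
Reagents that add atoms: Oxone (potassium peroxymonosulfate), [K+].[O-]S(=O)(=O)OO
Why: Shi epoxidation with the D-series catalyst attacks the ring alkene on the face anti to the side chain, and acid-catalysed Markovnikov transannular epoxide opening by the oxane hydroxyl at the tertiary carbon (inversion) closes the oxepane bridge and leaves the trans secondary alcohol; the cyclohexanol is kept unacylated here because a cis ester would open the epoxide by 1,3-participation.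

Step 10
Reactants: 20 (1R,2S,5S,7S,9R,10R,12S)-5-bromo-2,4,4,9-tetramethyl-3,8-dioxatricyclo[7.2.2.0^2,7]tridecane-10,12-diol
Product: 23 (1R,2S,5S,7S,9R,10R,12S)-5-bromo-10-hydroxy-2,4,4,9-tetramethyl-3,8-dioxatricyclo[7.2.2.0^2,7]tridecan-12-yl acetate, via 10-O-TES ether 21 (not isolated), via 10-O-TES 12-acetate 22 (not isolated)
Conditions: TESOTf (1.05 equiv), 2,6-lutidine, CH2Cl2, −78 °C; then Ac2O, DMAP, pyridine, 0 °C → rt; then HF·pyridine, THF, 0 °C
Reagents that add atoms: acetic anhydride, CC(=O)OC(C)=O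
Why: Site-selective acylation by transient protection: the exposed 10-OH is silylated first, the hindered 12-OH (pointing at the oxane oxygen) is then acetylated by DMAP-catalysed acylation, and fluoride removes the silyl ether; no stereocentre changes.

**Compound list**
1 | 3-methylphenol (m-cresol) | Cc1cccc(O)c1 | starting material
2 | tert-butyldimethyl(3-methylphenoxy)silane | Cc1cccc(O[Si](C)(C)C(C)(C)C)c1 | intermediate
3 | tert-butyldimethyl[(5-methylcyclohexa-1,4-dien-1-yl)oxy]silane | CC1=CCC=C(O[Si](C)(C)C(C)(C)C)C1 | intermediate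
4 | 4-methylpent-3-enoic acid | CC(C)=CCC(=O)O | starting material
5 | 1-(imidazol-1-yl)-4-methylpent-3-en-1-one (acyl imidazolide) | CC(C)=CCC(=O)n1ccnc1 | intermediate
6 | N-methoxy-N,4-dimethylpent-3-enamide | CC(C)=CCC(=O)N(C)OC | intermediate
7 | ethyl vinyl ether | C=COCC | starting material
8 | 1-ethoxyvinyllithium | [Li]C(=C)OCC | intermediate
9 | 2-ethoxy-6-methylhepta-1,5-dien-3-one | C=C(OCC)C(=O)CC=C(C)C | intermediate
10 | 6-methylhept-5-ene-2,3-dione | CC(=O)C(=O)CC=C(C)C | intermediate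
11 | (2S)-2-[(tert-butyldimethylsilyl)oxy]-6-methyl-2-[(1S)-4-methyl-2-oxocyclohex-4-en-1-yl]hept-5-en-3-one | O=C1CC(C)=CC[C@H]1[C@](C)(O[Si](C)(C)C(C)(C)C)C(=O)CC=C(C)C | intermediate
12 | (1S,6R)-6-[(2S,3S)-2-[(tert-butyldimethylsilyl)oxy]-3-hydroxy-6-methylhept-5-en-2-yl]-3-methylcyclohex-3-en-1-ol | O[C@H]1CC(C)=CC[C@H]1[C@](C)(O[Si](C)(C)C(C)(C)C)[C@@H](O)CC=C(C)C | intermediate
13 | (1S,6R)-6-[(2S,3S)-2,3-dihydroxy-6-methylhept-5-en-2-yl]-3-methylcyclohex-3-en-1-ol | O[C@H]1CC(C)=CC[C@H]1[C@](C)(O)[C@@H](O)CC=C(C)C | intermediate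
14 | (1S,6R)-6-[(2S,3S)-4-[(2S)-3,3-dimethyloxiran-2-yl]-2,3-dihydroxybutan-2-yl]-3-methylcyclohex-3-en-1-ol | O[C@H]1CC(C)=CC[C@H]1[C@](C)(O)[C@@H](O)C[C@@H]2OC2(C)C | intermediate
15 | (2S,3S,5R)-2-[(1R,6S)-6-hydroxy-4-methylcyclohex-3-en-1-yl]-5-(2-hydroxypropan-2-yl)-2-methyloxolan-3-ol | O[C@H]1CC(C)=CC[C@H]1[C@]2(C)O[C@@H](C(C)(C)O)C[C@@H]2O | intermediate
16 | tris(trimethylsilyl) ether of 15 | C[Si](C)(C)O[C@H]1CC(C)=CC[C@H]1[C@]2(C)O[C@@H](C(C)(C)O[Si](C)(C)C)C[C@@H]2O[Si](C)(C)C | intermediate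
17 | bis(trimethylsilyl) ether of 18 | C[Si](C)(C)O[C@H]1CC(C)=CC[C@H]1[C@]2(C)OC(C)(C)[C@@H](Br)C[C@@H]2O[Si](C)(C)C | intermediate
18 | (2S,3S,5S)-5-bromo-2-[(1R,6S)-6-hydroxy-4-methylcyclohex-3-en-1-yl]-2,6,6-trimethyloxan-3-ol | O[C@H]1CC(C)=CC[C@H]1[C@]2(C)OC(C)(C)[C@@H](Br)C[C@@H]2O | intermediate
19 | (1S,3S,4R,6R)-4-[(2S,3S,5S)-5-bromo-3-hydroxy-2,6,6-trimethyloxan-2-yl]-1-methyl-7-oxabicyclo[4.1.0]heptan-3-ol (epoxide anti to the oxanyl and hydroxyl groups) | O[C@H]1C[C@]3(C)O[C@@H]3C[C@H]1[C@]2(C)OC(C)(C)[C@@H](Br)C[C@@H]2O | intermediate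
20 | (1R,2S,5S,7S,9R,10R,12S)-5-bromo-2,4,4,9-tetramethyl-3,8-dioxatricyclo[7.2.2.0^2,7]tridecane-10,12-diol | O[C@H]1C[C@@]2(C)O[C@H]3C[C@H](Br)C(C)(C)O[C@@]3(C)[C@@H]1C[C@H]2O | intermediate
21 | 10-O-triethylsilyl ether of 20 | O[C@H]1C[C@@]2(C)O[C@H]3C[C@H](Br)C(C)(C)O[C@@]3(C)[C@@H]1C[C@H]2O[Si](CC)(CC)CC | intermediate
22 | 10-O-triethylsilyl ether of 23 | CC(=O)O[C@H]1C[C@@]2(C)O[C@H]3C[C@H](Br)C(C)(C)O[C@@]3(C)[C@@H]1C[C@H]2O[Si](CC)(CC)CC | intermediate
23 | (1R,2S,5S,7S,9R,10R,12S)-5-bromo-10-hydroxy-2,4,4,9-tetramethyl-3,8-dioxatricyclo[7.2.2.0^2,7]tridecan-12-yl acetate (CNP0247588.2) | CC(=O)O[C@H]1C[C@@]2(C)O[C@H]3C[C@H](Br)C(C)(C)O[C@@]3(C)[C@@H]1C[C@H]2O | target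

**Totals**
Total step count: 10. Longest linear sequence: 8 (steps 1, 2, 5–10; the branch through steps 3 and 4 is equally long).

**Steps most likely to fail and fallbacks**

Step 8 (proposed ring expansion). Elimination to the isopropenyl oxolane or incomplete isomerisation of the tertiary bromide could defeat it. The fallback uses the established bromonium route: triol 13 is treated with 2,4,4,6-tetrabromocyclohexa-2,5-dienone in MeNO2 at −20 °C. 6-endo bromoetherification of the prenyl alkene by the tertiary alcohol gives 18 directly, together with its C-5 epimer, (2S,3S,5R)-5-bromo-2-[(1R,6S)-6-hydroxy-4-methylcyclohex-3-en-1-yl]-2,6,6-trimethyloxan-3-ol F1, which is removed by chromatography. This sets out from 13 and returns at 18 (steps 7 and 8 are bypassed), at the price of no control over the bromine-bearing centre and possible competing capture at the ring alkene.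

Step 9 (transannular etherification). The hydroxyl may attack the secondary epoxide carbon instead (six-membered ring, 2-oxabicyclo[3.3.1] isomer), or the tertiary cation may eliminate. In the fallback, ring epoxide 19 is isolated after the Shi epoxidation and isomerised with Cp2TiCl (Cp2TiCl2, Mn, THF) to the exocyclic allylic alcohol (1S,2R,4R)-2-[(2S,3S,5S)-5-bromo-3-hydroxy-2,6,6-trimethyloxan-2-yl]-5-methylidenecyclohexane-1,4-diol F2, which keeps the C–O bond at the secondary carbon. A cobalt–salen hydrogen-atom-transfer Markovnikov hydroalkoxylation (N-fluoro-2,4,6-trimethylpyridinium salt, PhSiH3) then places the ether oxygen at the tertiary carbon only, returning at 20.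

Step 10 (site-selective acetylation). Silylation may not discriminate the two secondary hydroxyls well enough. In the fallback, diol 20 is acetylated exhaustively (Ac2O, DMAP) to the diacetate (1R,2S,5S,7S,9R,10R,12S)-5-bromo-2,4,4,9-tetramethyl-3,8-dioxatricyclo[7.2.2.0^2,7]tridecane-10,12-diyl diacetate F3. The exposed 10-acetate is then cleaved selectively (K2CO3, MeOH, 0 °C, or a lipase), returning at 23.

**Further compounds**
F1 | step 8 | (2S,3S,5R)-5-bromo-2-[(1R,6S)-6-hydroxy-4-methylcyclohex-3-en-1-yl]-2,6,6-trimethyloxan-3-ol | O[C@H]1CC(C)=CC[C@H]1[C@]2(C)OC(C)(C)[C@H](Br)C[C@@H]2O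
F2 | step 9 | (1S,2R,4R)-2-[(2S,3S,5S)-5-bromo-3-hydroxy-2,6,6-trimethyloxan-2-yl]-5-methylidenecyclohexane-1,4-diol | O[C@H]1CC(=C)[C@H](O)C[C@H]1[C@]2(C)OC(C)(C)[C@@H](Br)C[C@@H]2O
F3 | step 10 | (1R,2S,5S,7S,9R,10R,12S)-5-bromo-2,4,4,9-tetramethyl-3,8-dioxatricyclo[7.2.2.0^2,7]tridecane-10,12-diyl diacetate | CC(=O)O[C@H]1C[C@@]2(C)O[C@H]3C[C@H](Br)C(C)(C)O[C@@]3(C)[C@@H]1C[C@H]2OC(C)=O
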